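(The runs were generated by integration on assumed constants; scatter was added.)

1. In a closed flask the books balance: each mole of starting material charged stands either as starting material left or as something made from it. So I kept my ledger on the starting material, which in Tuesday's and Wednesday's is the limiting reagent together with the salt at 1.00 equiv.

| setting | alpha | Tuesday's | Wednesday's |
|---|---|---|---|
| starting material | 0.20 M | 0.20 M | 0.20 M |
| salt in the second phase | 1.5 equiv | 1.00 equiv | 1.00 equiv |
| spent carrier | 2.3 mol% | 2.3 mol% | 2.3 mol% |
| temperature | 70 °C | 40 °C | 70 °C |
| remark | run made earlier |  |  |
| time |  | 1.5 d | 5.0 d |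
| volume of the second phase over the first |  | 1.0 | 1.0 |

alpha run (percent of the starting material charged)

| time / h | target / % |
|---|---|
| 2.00 | 4.5 |
| 4.00 | 9.8 |
| 6.00 | 14.7 |
| 8.00 | 18.1 |
| 10.0 | 22.7 |
| 12.0 | 26.5 |

(each reading ± 0.5 percentage points)

- charges count per volume of the first phase; a concentration in a rate is the amount of a species over the volume of its own phase; every rate counts per litre of the first phase
- the earlier runs hold the two phases in the same ratio of volumes as the flask asked about
- the earlier runs do not show what temperature does; that part of a forecast is a guess

- the flask that ends with the higher amount of target, in percent of the starting material charged, or "neither" when 2 percentage points or less lies between them (Tuesday's / Wednesday's / neither)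
- final target, as a percentage of the starting material charged, in Tuesday's
- final target, as a percentage of the starting material charged, in Wednesday's

2. I worked in powers of ten. The alpha run's last reading was 26.5 % target at 12.0 h; booking all the rest as starting material left 73.5 % of the charge. Decades of starting material lost per hour then came to 0.0111 /h; this is my decade rate.

3. Wednesday's stood at the alpha run's temperature, so if that rate held, its 5.0 d booked 1.34 decades: 4.57 % left and 95.4 % as target. That entry was an extrapolation to ten times the alpha run's time, with less salt.

4. Tuesday's, booked even at 70 °C, held 0.401 decades, fewer than Wednesday's. Its rate at 40 °C was a guess, but a slower one there widened the gap, so I chose Wednesday's.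

5. The forecast also chose Wednesday's, with 6 % (3 % to 14 %) for Tuesday's and 75 % (50 % to 95 %) for Wednesday's, lower than my entry. One of its grounds: “Carrier decay over five days at 70 °C, unseen in 12 h, could lower this further.”

6. Wednesday's gave more: Wednesday's ended at 82.7 % target, 7.7 percentage points above the forecast, and Tuesday's at 6.81 %. Wednesday's still held 10.0 % of its starting material at 5.00 d. Read back, that remainder gives an average decade rate of 0.00833 /h, lower than 0.0111 /h, at 0.750 of it.

    spent carrier + salt in the second phase ⇌ fresh carrier + spent salt in the second phase (K = 8.20, k = 140 /M/h, Ea = 64.0 kJ/mol, ΔH = −35.0 kJ/mol)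
    target + fresh carrier ⇌ isomer of the product + fresh carrier, rate k2*[target]*[fresh carrier] forward; the back reaction follows from the equilibrium constant (K = 0.120, k = 0.560 /M/h, Ea = 66.0 kJ/mol, ΔH = −51.0 kJ/mol)
    2 starting material → homo dimer (k = 5.90 × 10⁻⁴ /M/h, Ea = 93.0 kJ/mol)
    starting material + fresh carrier → target + spent carrier (k = 5.90 /M/h, Ea = 77.0 kJ/mol)
    (constants at 70 °C)

7. Tuesday's own decade rate, from its 6.81 %, was 8.51 × 10⁻⁴ /h, against 0.0111 /h in the alpha run. For a neighbouring flask, the same as Tuesday's but with 0.92 mol% of spent carrier instead of 2.3 mol%, I scaled that rate with the carrier and booked 0.0122 decades, or 2.77 % target. The computed flask gave 2.79 %.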